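## Retrosynthetic overview
- The C6 prenyl group comes from O5. The target is the formal [1,3] O→C shift isomer of its 5-O-prenyl ether, so this ether both masks 5-OH and supplies the prenyl group.
- Ring C is the only ring built and is made last. The O1–C2 and C3–OH bonds and both stereocentres come from a 2'-hydroxychalcone in one flask, by enantioselective epoxidation followed by 6-endo opening of the epoxide by the phenol.
- The chalcone Cα=Cβ bond comes from a Claisen–Schmidt condensation of isovanillin (ring B) with 2-hydroxy-4-methoxy-6-prenyloxyacetophenone (ring A).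
- That ketone comes from mono-O-prenylation of symmetrical 2',6'-dihydroxy-4'-methoxyacetophenone. This leaves one free ortho phenol, so ring closure can only give the 6-prenyl series.

Assumption: 1 is bought as a catalogue compound, and the pipecolic-acid-derived ligand, accessible in both mirror-image forms, is defined as the enantiomer that gives the (αR,βS) epoxide; the sense is checked on the first run (HPLC/CD).

## Route

Step 1
Reactants: 1 2',6'-dihydroxy-4'-methoxyacetophenone; 2 prenyl bromide (1-bromo-3-methylbut-2-ene)
Product: 3 1-[2-hydroxy-4-methoxy-6-(3-methylbut-2-enyloxy)phenyl]ethanone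
Conditions: 2 (1.05 equiv), K2CO3 (1.5 equiv), acetone, reflux, 6 h
Reagents that add atoms: none
Why: Williamson O-alkylation, in which the two phenols of 1 are equivalent by symmetry, the phenoxide is O-alkylated by the primary allylic bromide in acetone, and the remaining phenol is held in a strong hydrogen bond to the ketone so a second alkylation is slow; no stereocentre is formed.

Step 2
Reactants: 3 1-[2-hydroxy-4-methoxy-6-(3-methylbut-2-enyloxy)phenyl]ethanone; 4 isovanillin (3-hydroxy-4-methoxybenzaldehyde)
Product: 5 (E)-3-(3-hydroxy-4-methoxyphenyl)-1-[2-hydroxy-4-methoxy-6-(3-methylbut-2-enyloxy)phenyl]prop-2-en-1-one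
Conditions: KOH (50% aq, 10 equiv), EtOH, N2, 0 °C to rt, 48 h; then cold 1 M HCl to pH 5
Reagents that add atoms: none
Why: Claisen–Schmidt (crossed aldol) condensation, in which the methyl ketone enolate adds to the non-enolisable aldehyde (its phenoxide is meta to the formyl group and does not quench it), E1cB loss of water gives only the E-enone, and strong base holds the product open as its 2'-phenoxide; no stereocentre is formed.

Step 3
Reactants: 5 (E)-3-(3-hydroxy-4-methoxyphenyl)-1-[2-hydroxy-4-methoxy-6-(3-methylbut-2-enyloxy)phenyl]prop-2-en-1-one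
Product: 7 (2R,3R)-3-hydroxy-2-(3-hydroxy-4-methoxyphenyl)-7-methoxy-5-(3-methylbut-2-enyloxy)chroman-4-one, via (αR,βS)-epoxychalcone 6 (not isolated)
Conditions: Sc(OTf)3 (10 mol %), N,N'-dioxide ligand PiPr2 [1,1'-(propane-1,3-diyl)bis{2-[(2,6-diisopropylphenyl)carbamoyl]piperidine 1-oxide}, 11 mol %, enantiomer chosen for the required (αR,βS) epoxide], 30% aq H2O2 (2 equiv), THF, 30 °C, 24 h; then 45 °C until 6 is consumed; recrystallise
Reagents that add atoms: hydrogen peroxide, OO
Why: Proposed new method: an enantioselective, base-free interrupted Algar–Flynn–Oyamada reaction, in which the free 2'-OH/C=O pair of 5 chelates the chiral N,N'-dioxide–Sc(OTf)3 complex (trivalent scandium), the rigid chelate lowers the LUMO of this electron-rich enone and exposes one face of Cβ to ligand-bound H2O2, Weitz–Scheffer-type conjugate addition and O–O closure give the trans-(αR,βS)-epoxide 6 (this sets C3 as R), and the same Lewis acid then activates the benzylic, p-methoxy-stabilised Cβ–O bond for anti 6-endo attack by the only free ortho phenol (inversion, βS to 2R, hence 2,3-trans), while the absence of base suppresses 5-exo closure to aurone-type products, over-oxidation to the flavonol and epimerisation; the closest known reaction types are the N,N'-dioxide–Sc(OTf)3/H2O2 epoxidation of simple chalcones and the acid-induced cyclisation of deprotected 2'-O-MOM epoxychalcones, which have not been merged or run on an unprotected 2'-hydroxychalcone.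

Step 4
Reactants: 7 (2R,3R)-3-hydroxy-2-(3-hydroxy-4-methoxyphenyl)-7-methoxy-5-(3-methylbut-2-enyloxy)chroman-4-one
Product: 8 (2R,3R)-3,5-dihydroxy-2-(3-hydroxy-4-methoxyphenyl)-7-methoxy-6-(3-methylbut-2-enyl)chroman-4-one (target)
Conditions: montmorillonite K10 (oven-dried, 2 wt equiv), CH2Cl2, 0 °C to rt
Reagents that add atoms: none
Why: Clay-catalysed formal [1,3] O→C prenyl shift of an aryl prenyl ether, in which acid sites ionise the O5–prenyl bond to a tight phenol/prenyl-cation pair that recombines through its primary terminus at the adjacent free ortho carbon C6 (C4a is blocked, and C6 is activated by O5 and the 7-OMe), the released 5-OH is tied up by hydrogen bonding to C4=O, which slows chroman formation, and neither stereocentre is touched.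

## Compound list
1 | 2',6'-dihydroxy-4'-methoxyacetophenone | CC(=O)c1c(O)cc(OC)cc1O | starting material
2 | prenyl bromide (1-bromo-3-methylbut-2-ene) | CC(C)=CCBr | starting material
3 | 1-[2-hydroxy-4-methoxy-6-(3-methylbut-2-enyloxy)phenyl]ethanone | CC(=O)c1c(O)cc(OC)cc1OCC=C(C)C | intermediate
4 | isovanillin (3-hydroxy-4-methoxybenzaldehyde) | COc1ccc(C=O)cc1O | starting material
5 | (E)-3-(3-hydroxy-4-methoxyphenyl)-1-[2-hydroxy-4-methoxy-6-(3-methylbut-2-enyloxy)phenyl]prop-2-en-1-one | COc1ccc(/C=C/C(=O)c2c(O)cc(OC)cc2OCC=C(C)C)cc1O | intermediate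
6 | (αR,βS)-epoxychalcone, [(2R,3S)-3-(3-hydroxy-4-methoxyphenyl)oxiran-2-yl][2-hydroxy-4-methoxy-6-(3-methylbut-2-enyloxy)phenyl]methanone | COc1ccc([C@@H]2O[C@H]2C(=O)c3c(O)cc(OC)cc3OCC=C(C)C)cc1O | intermediate
7 | (2R,3R)-3-hydroxy-2-(3-hydroxy-4-methoxyphenyl)-7-methoxy-5-(3-methylbut-2-enyloxy)chroman-4-one | COc1ccc([C@H]2Oc3cc(OC)cc(OCC=C(C)C)c3C(=O)[C@@H]2O)cc1O | intermediate
8 | (2R,3R)-3,5-dihydroxy-2-(3-hydroxy-4-methoxyphenyl)-7-methoxy-6-(3-methylbut-2-enyl)chroman-4-one | COc1ccc([C@H]2Oc3cc(OC)c(CC=C(C)C)c(O)c3C(=O)[C@@H]2O)cc1O | target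

## Step count
Total step count: 4. Longest linear sequence: 4 steps (1 → 3 → 5 → 7 → 8).

## Three steps most likely to fail

**Step 3 (the proposed new step).**
- Risks:
  - The doubly electron-rich enone may convert slowly.
  - Sc(OTf)3 may promote oxa-Michael closure of 5 to the racemic flavanone.
  - Partial SN1 character at Cβ may give some 2,3-cis isomer. This differs only at C2 and should equilibrate to trans.
  - The ee may be only moderate.
  - The prenyl ether may be lost early.
- Fallback (known chemistry): it sets out from 5 and comes back at 7.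
  - Both phenols of 5 are capped with MOMCl and NaH in THF–DMF at 0 °C to give the bis-MOM chalcone F1.
  - Juliá–Colonna epoxidation (poly-L-leucine, urea–H2O2, DBU, THF, rt) gives the (αR,βS)-bis-MOM epoxychalcone F2.
  - Dilute HCl in MeOH (rt to 40 °C, monitored so the prenyl ether survives) removes both MOM groups. The freed 2'-phenol then opens the epoxide at the benzylic carbon to give 7, which is recrystallised to raise the ee.

**Step 4.**
- Risks:
  - The prenyl group may migrate to C8.
  - It may simply be lost.
  - The new 6-prenyl group may cyclise onto 5-OH to give a dimethylchroman.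
  - The 6- and 8-isomers are told apart by HMBC from the chelated 5-OH.
- Fallback: it sets out from 7 and comes back at 8, replacing the rearrangement by a cross-coupling.
  - The prenyl ether is removed with Pd(PPh3)4 (zerovalent palladium, 5 mol %) and morpholine in THF to give (2R,3R)-7,4'-di-O-methyltaxifolin F3.
  - BnNMe3ICl2 and CaCO3 in CH2Cl2–MeOH at rt iodinate the position ortho to the chelated 5-OH to give the 6-iodo dihydroflavonol F4.
  - Stille coupling with tributyl(3-methylbut-2-enyl)stannane (Pd(PPh3)4, DMF, 80 °C) gives 8.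

**Step 2.**
- Risks:
  - The unprotected phenolic aldehyde may condense sluggishly.
  - The chalcone may drift to the flavanone during the long reaction or on acidification.
- Fallback: it sets out from 3 and 4 and comes back at 5, replacing the one-pot thermodynamic condensation by a directed kinetic aldol followed by a separate elimination.
  - 4 is silylated (TBSCl, imidazole, DMF) to give O-TBS-isovanillin F5.
  - The dianion of 3 (LiN(SiMe3)2, 2.2 equiv, THF, −78 °C) is added to it to give the racemic β-hydroxy ketone F6.
  - Brief treatment with KOH in MeOH at rt causes E1cB dehydration and cleaves the aryl silyl ether to give 5.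

## Further compounds
F1 | step 3 | (E)-1-[4-methoxy-2-(methoxymethoxy)-6-(3-methylbut-2-enyloxy)phenyl]-3-[4-methoxy-3-(methoxymethoxy)phenyl]prop-2-en-1-one | COCOc1cc(/C=C/C(=O)c2c(OCOC)cc(OC)cc2OCC=C(C)C)ccc1OC
F2 | step 3 | {(2R,3S)-3-[4-methoxy-3-(methoxymethoxy)phenyl]oxiran-2-yl}[4-methoxy-2-(methoxymethoxy)-6-(3-methylbut-2-enyloxy)phenyl]methanone | COCOc1cc([C@@H]2O[C@H]2C(=O)c3c(OCOC)cc(OC)cc3OCC=C(C)C)ccc1OC
F3 | step 4 | (2R,3R)-3,5-dihydroxy-2-(3-hydroxy-4-methoxyphenyl)-7-methoxychroman-4-one | COc1ccc([C@H]2Oc3cc(OC)cc(O)c3C(=O)[C@@H]2O)cc1O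
F4 | step 4 | (2R,3R)-3,5-dihydroxy-2-(3-hydroxy-4-methoxyphenyl)-6-iodo-7-methoxychroman-4-one | COc1ccc([C@H]2Oc3cc(OC)c(I)c(O)c3C(=O)[C@@H]2O)cc1O
F5 | step 2 | 3-(tert-butyldimethylsilyloxy)-4-methoxybenzaldehyde | COc1ccc(C=O)cc1O[Si](C)(C)C(C)(C)C
F6 | step 2 | 3-[3-(tert-butyldimethylsilyloxy)-4-methoxyphenyl]-3-hydroxy-1-[2-hydroxy-4-methoxy-6-(3-methylbut-2-enyloxy)phenyl]propan-1-one (racemic) | COc1ccc(C(O)CC(=O)c2c(O)cc(OC)cc2OCC=C(C)C)cc1O[Si](C)(C)C(C)(C)C
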